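Plan: Locants are germacranolide ones (carbocycle C1–C10; C11, C12, C13 = lactone α-carbon, carbonyl, exocyclic CH2; lactone O on C6). Enabling feature: C3 (ketone) and C8 (acyloxy carbinol) lie 1,6 across the ten-membered ring, and the Z alkene C4=C5 adjoins the cis-lactone carbons C6/C7, so C3–C8 is the footprint of a six-membered ring A, a cyclohexa-1,3-diene (C4=C5–C6=C7) held between two carbinol carbons.
Cuts (retro): C8 ester and C1 silyl ether; the ten-membered ring ← glycol cleavage of a temporary C3–C8 bond in a cis-fused tricycle; C1/C10 diol ← alkene C1=C10 ← ring-closing metathesis; C3–C2 ← allylation; lactone bonds O–C6 and C11–C7 together ← one palladium-catalysed annulation of 2-bromoacrylic acid onto the diene; C8–C9 ← methallylation; ring A ← a dearomatised guaiacol.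
Forward order: arene → ring A (dienone ketal) → C8 carbinol → lactone ring → C3 carbinol → ring B (metathesis) → C1/C10 diol → ten-membered ring (C3–C8 cleavage) → C8 alcohol → angelate.
Stereochemistry: an enantioselective methallylation sets a temporary centre at C8; it directs the annulation (C7, then C6 by cis closure); dihydroxylation on the convex face of the cis-fused tricycle sets C10, and oxidation then hydroxyl-directed reduction sets C1; C8 is re-made by 1,3-syn reduction from C10–OH; the 4Z geometry comes from ring A.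

Key step: step 3

Remark (assumption): 16, 19 and 20 are written as open hydroxy ketones; a 3,10-hemiketal is a ring–chain tautomer of the same constitution and is not treated as a separate compound.
Remark (assumption): the sense of induction in step 2 is secured by the choice of ligand antipode; the antipode that gives (1S)-4 is meant.

Step 1
Reactants: 1 2-methoxy-3-methylphenol
Product: 2 6,6-dimethoxy-5-methylcyclohexa-2,4-dien-1-one
Conditions: PhI(OAc)2, MeOH, 0 °C
Reagents that add atoms: methanol, CO
Why: Oxidative dearomatisation of a 2-methoxyphenol by a hypervalent iodine diacetate (methanol adds to the methoxy-bearing carbon) should give the ortho-quinone monoketal, whose C5 methyl group slows the [4+2] dimerisation usual for such dienones; no stereocentre is formed.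

Step 2
Reactants: 2 6,6-dimethoxy-5-methylcyclohexa-2,4-dien-1-one; 3 4,4,5,5-tetramethyl-2-(2-methylprop-2-en-1-yl)-1,3,2-dioxaborolane
Product: 4 (1S)-6,6-dimethoxy-5-methyl-1-(2-methylprop-2-en-1-yl)cyclohexa-2,4-dien-1-ol
Conditions: CuF2·2H2O (3 mol %), i-Pr-DuPHOS (6 mol %, antipode giving (1S)-4), La(OiPr)3 (4.5 mol %), DMF, −40 °C
Reagents that add atoms: none
Why: Copper-catalysed enantioselective allylboration of a ketone (CuF–chiral bisphosphine with a lanthanum alkoxide co-catalyst) should add the 2-methylallyl group 1,2 through a six-membered transition state, the ligand choosing the carbonyl face between the flat CH=CH flank and the bulky ketal flank, which sets the temporary C8 carbinol as (S) while the low temperature outruns dimerisation of 2.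

Step 3
Reactants: 4 (1S)-6,6-dimethoxy-5-methyl-1-(2-methylprop-2-en-1-yl)cyclohexa-2,4-dien-1-ol; 5 2-bromoprop-2-enoic acid
Product: 6 (3aS,4S,7aS)-4-hydroxy-5,5-dimethoxy-6-methyl-3-methylidene-4-(2-methylprop-2-en-1-yl)-3a,4,5,7a-tetrahydro-1-benzofuran-2(3H)-one
Conditions: Pd(OAc)2 (5 mol %), PPh3 (10 mol %), KOAc, n-Bu4NCl, DMF, 80 °C
Reagents that add atoms: none
Why: Zerovalent palladium inserts into the C–Br bond of the 2-bromoacrylate, the α-carboxyvinyl–palladium species adds syn across C6=C7 with carbon at the CH terminus C7, and the resulting η3-allyl complex (C6–C5–C4) is captured at C6 by the carboxylate held on the same face, which releases the lactone and the catalyst. The closest known reaction type is the Larock heteroannulation of cyclic 1,3-dienes with vinylic halides that carry a carboxylic acid. The lactone ring closes in a 5-exo mode on the allyl terminus (attack at C4 would need a seven-membered ring), and because the two new bonds span adjacent carbons of a six-membered ring the fusion must be cis. C7 is set by 1,2-induction from the quaternary carbinol C8: the vinyl group should enter on the face of the small hydroxyl and anti to the 2-methylallyl arm, the syn-to-oxygen preference of o-quinol-type dienes, and C6 follows from C7 through the cis closure. The step needs regioselectivity (C7 against the methyl-bearing terminus C4), which the substitution pattern secures, and chemoselectivity for the diene over the isolated 1,1-disubstituted alkene; the weak acetate base keeps the tertiary homoallylic alcohol from retro-allylation and from transesterifying the new lactone.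

Step 4
Reactants: 6 (3aS,4S,7aS)-lactone ketal
Product: 7 (3aS,4S,7aS)-4-hydroxy-6-methyl-3-methylidene-4-(2-methylprop-2-en-1-yl)-3a,7a-dihydro-1-benzofuran-2,5(3H,4H)-dione
Conditions: PPTS, acetone–H2O, 40 °C
Reagents that add atoms: water, O
Why: Acid-catalysed ketal hydrolysis through the allyl-stabilised oxocarbenium ion should unveil the C3 ketone, which is non-enolisable (sp2 C4 on one side, quaternary C8 on the other) and so cannot drift toward an arene; no stereocentre changes.

Step 5
Reactants: 7 (3aS,4S,7aS)-hydroxy enone lactone; 8 3-bromoprop-1-ene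
Product: 9 (3aS,4S,5R,7aS)-4,5-dihydroxy-6-methyl-3-methylidene-4-(2-methylprop-2-en-1-yl)-5-(prop-2-en-1-yl)-3a,4,5,7a-tetrahydro-1-benzofuran-2(3H)-one
Conditions: Zn, THF–sat. aq. NH4Cl, 0 °C to rt
Reagents that add atoms: none
Why: Barbier allylation (allylzinc bromide formed in the flask) should add 1,2 to the ketone and leave the lactone alone, attack being expected anti to the axial C8–O bond (polar Felkin–Anh, axial attack on the conformer with the 2-methylallyl group equatorial), which gives the cis-diol with the two allyl arms cis; this C3 centre is temporary.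

Step 6
Reactants: 9 (3aS,4S,5R,7aS)-diallyl cis-diol
Product: 10 (3aS,5aR,9aS,9bS)-5a,9a-dihydroxy-5,8-dimethyl-1-methylidene-3a,5a,6,9,9a,9b-hexahydronaphtho[2,1-b]furan-2(1H)-one
Conditions: second-generation Grubbs catalyst, (H2IMes)(PCy3)Cl2Ru=CHPh (5 mol %), CH2Cl2, 40 °C
Reagents that add atoms: none
Why: Ring-closing metathesis of the cis allyl and 2-methylallyl arms should close ring B as a trisubstituted cyclohexene with loss of ethene, the electron-poor 1,1-disubstituted methylidene lactone and the hindered ring-A alkene staying out.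

Step 7
Reactants: 10 (3aS,5aR,9aS,9bS)-cis-fused tricyclic diol
Product: 11 (3aS,5aR,7R,8S,9aS,9bS)-5a,7,8,9a-tetrahydroxy-5,8-dimethyl-1-methylidene-3a,5a,6,7,8,9,9a,9b-octahydronaphtho[2,1-b]furan-2(1H)-one
Conditions: K2OsO4·2H2O (2 mol %), NMO, acetone–H2O, 0 °C
Reagents that add atoms: N-methylmorpholine N-oxide, C[N+]1([O-])CCOCC1; water, O
Why: Upjohn dihydroxylation should take the most electron-rich alkene, C1=C10 (C4=C5 is deactivated by two allylic C–O bonds and shielded, the methylidene lactone is electron-poor), from the convex face of the cis-fused ring system, the face of the two angular hydroxyls, which sets C10 (S) and places C1–OH provisionally cis to it.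

Step 8
Reactants: 11 (3aS,5aR,7R,8S,9aS,9bS)-tetraol
Product: 12 (3aS,5aR,8S,9aS,9bS)-5a,8,9a-trihydroxy-5,8-dimethyl-1-methylidene-3a,5a,6,8,9,9a-hexahydronaphtho[2,1-b]furan-2,7(1H,9bH)-dione
Conditions: IBX, DMSO, rt
Reagents that add atoms: none
Why: IBX oxidation should take the only secondary alcohol (C1) to the ketone without cleaving the 1,2-diol, the tertiary hydroxyls being inert, which prepares C1 for inversion.

Step 9
Reactants: 12 (3aS,5aR,8S,9aS,9bS)-hydroxy ketone
Product: 13 (3aS,5aR,7S,8S,9aS,9bS)-5a,7,8,9a-tetrahydroxy-5,8-dimethyl-1-methylidene-3a,5a,6,7,8,9,9a,9b-octahydronaphtho[2,1-b]furan-2(1H)-one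
Conditions: Me4NBH(OAc)3, MeCN–AcOH, −20 °C
Reagents that add atoms: none
Why: Hydroxyl-directed reduction (Evans–Saksena) should deliver hydride to the C1 ketone from the convex face, where the C10 and C3 hydroxyls bind the borohydride and the other face is blocked by ring A, giving C1–OH trans to C10–OH, that is (1S), in a medium that leaves the methylidene lactone untouched.

Step 10
Reactants: 13 (3aS,5aR,7S,8S,9aS,9bS)-tetraol
Product: 14 (3aS,5aR,7S,8S,9aS,9bS)-5a,8,9a-trihydroxy-5,8-dimethyl-1-methylidene-7-[(triethylsilyl)oxy]-3a,5a,6,7,8,9,9a,9b-octahydronaphtho[2,1-b]furan-2(1H)-one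
Conditions: Et3SiOTf, 2,6-lutidine, CH2Cl2, −78 °C
Reagents that add atoms: triethylsilyl trifluoromethanesulfonate, CC[Si](CC)(CC)OS(=O)(=O)C(F)(F)F
Why: Silylation with a silyl triflate at low temperature should take the only secondary hydroxyl (C1) and leave the three tertiary ones, so that C1/C10 no longer form a free glycol and C1–OH is masked for the later acylation.

Step 11
Reactants: 14 (3aS,5aR,7S,8S,9aS,9bS)-silyl ether triol
Product: 16 (3aR,4R,6S,7S,10Z,11aS)-4,6-dihydroxy-6,10-dimethyl-3-methylidene-7-[(triethylsilyl)oxy]-3a,4,5,6,7,8-hexahydrocyclodeca[b]furan-2,9(3H,11aH)-dione, via diketone 15 (not isolated)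
Conditions: Pb(OAc)4, CH2Cl2, 0 °C; then Et2BOMe, THF–MeOH, −78 °C, NaBH4
Reagents that add atoms: none
Why: Criegee glycol cleavage of the only free vicinal diol (cis, tertiary–tertiary) should cut the temporary C3–C8 bond and release the ten-membered ring with the Z enone inherited from ring A, after which Narasaka–Prasad reduction through the diethylboron chelate of C10–OH and the C8 ketone delivers hydride 1,3-syn (C7 and C1 branches equatorial on the chelate chair) and sets C8 (R) without touching the unchelated enone; the β-acyloxy ketone 15 is reduced at once to forestall enolisation toward C7.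

Step 12
Reactants: 16 (3aR,4R,6S,7S,10Z,11aS)-C8 alcohol; 17 (2Z)-2-methylbut-2-enoic acid (angelic acid)
Product: 19 (3aR,4R,6S,7S,10Z,11aS)-6-hydroxy-6,10-dimethyl-3-methylidene-2,9-dioxo-7-[(triethylsilyl)oxy]-2,3,3a,4,5,6,7,8,9,11a-decahydrocyclodeca[b]furan-4-yl (2Z)-2-methylbut-2-enoate, via mixed anhydride 18 (not isolated)
Conditions: 17, 2,4,6-trichlorobenzoyl chloride, Et3N, toluene, rt; then 16, toluene, 80 °C
Reagents that add atoms: 2,4,6-trichlorobenzoyl chloride, O=C(Cl)c1c(Cl)cc(Cl)cc1Cl (its atoms stay in intermediate 18 only)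
Why: Yamaguchi esterification through the mixed anhydride should acylate the only free secondary hydroxyl (C8), the tertiary C10–OH being inert, and without DMAP the angelate should not isomerise to the tiglate; no stereocentre is touched.

Step 13
Reactants: 19 (3aR,4R,6S,7S,10Z,11aS)-angelate silyl ether
Product: 20 (3aR,4R,6S,7S,10Z,11aS)-6,7-dihydroxy-6,10-dimethyl-3-methylidene-2,9-dioxo-2,3,3a,4,5,6,7,8,9,11a-decahydrocyclodeca[b]furan-4-yl (2Z)-2-methylbut-2-enoate
Conditions: HF·pyridine, THF, 0 °C
Reagents that add atoms: none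
Why: Fluoride desilylation under mildly acidic conditions should free C1–OH without base, so the β-hydroxy ketone, the angelate and the methylidene lactone survive.

Compound list
1 | 2-methoxy-3-methylphenol | COc1c(C)cccc1O | starting material
2 | 6,6-dimethoxy-5-methylcyclohexa-2,4-dien-1-one | COC1(OC)C(C)=CC=CC1=O | intermediate
3 | 4,4,5,5-tetramethyl-2-(2-methylprop-2-en-1-yl)-1,3,2-dioxaborolane | C=C(C)CB1OC(C)(C)C(C)(C)O1 | starting material
4 | (1S)-6,6-dimethoxy-5-methyl-1-(2-methylprop-2-en-1-yl)cyclohexa-2,4-dien-1-ol | COC1(OC)C(C)=CC=C[C@@]1(O)CC(C)=C | intermediate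
5 | 2-bromoprop-2-enoic acid | C=C(Br)C(=O)O | starting material
6 | (3aS,4S,7aS)-4-hydroxy-5,5-dimethoxy-6-methyl-3-methylidene-4-(2-methylprop-2-en-1-yl)-3a,4,5,7a-tetrahydro-1-benzofuran-2(3H)-one | C=C1C(=O)O[C@H]2C=C(C)C(OC)(OC)[C@](O)(CC(C)=C)[C@@H]12 | intermediate
7 | (3aS,4S,7aS)-4-hydroxy-6-methyl-3-methylidene-4-(2-methylprop-2-en-1-yl)-3a,7a-dihydro-1-benzofuran-2,5(3H,4H)-dione | C=C1C(=O)O[C@H]2C=C(C)C(=O)[C@](O)(CC(C)=C)[C@@H]12 | intermediate
8 | 3-bromoprop-1-ene (allyl bromide) | C=CCBr | starting material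
9 | (3aS,4S,5R,7aS)-4,5-dihydroxy-6-methyl-3-methylidene-4-(2-methylprop-2-en-1-yl)-5-(prop-2-en-1-yl)-3a,4,5,7a-tetrahydro-1-benzofuran-2(3H)-one | C=C1C(=O)O[C@H]2C=C(C)[C@](O)(CC=C)[C@](O)(CC(C)=C)[C@@H]12 | intermediate
10 | (3aS,5aR,9aS,9bS)-5a,9a-dihydroxy-5,8-dimethyl-1-methylidene-3a,5a,6,9,9a,9b-hexahydronaphtho[2,1-b]furan-2(1H)-one | C=C1C(=O)O[C@H]2C=C(C)[C@]3(O)CC=C(C)C[C@]3(O)[C@@H]12 | intermediate
11 | (3aS,5aR,7R,8S,9aS,9bS)-5a,7,8,9a-tetrahydroxy-5,8-dimethyl-1-methylidene-3a,5a,6,7,8,9,9a,9b-octahydronaphtho[2,1-b]furan-2(1H)-one | C=C1C(=O)O[C@H]2C=C(C)[C@]3(O)C[C@@H](O)[C@@](C)(O)C[C@]3(O)[C@@H]12 | intermediate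
12 | (3aS,5aR,8S,9aS,9bS)-5a,8,9a-trihydroxy-5,8-dimethyl-1-methylidene-3a,5a,6,8,9,9a-hexahydronaphtho[2,1-b]furan-2,7(1H,9bH)-dione | C=C1C(=O)O[C@H]2C=C(C)[C@]3(O)CC(=O)[C@@](C)(O)C[C@]3(O)[C@@H]12 | intermediate
13 | (3aS,5aR,7S,8S,9aS,9bS)-5a,7,8,9a-tetrahydroxy-5,8-dimethyl-1-methylidene-3a,5a,6,7,8,9,9a,9b-octahydronaphtho[2,1-b]furan-2(1H)-one | C=C1C(=O)O[C@H]2C=C(C)[C@]3(O)C[C@H](O)[C@@](C)(O)C[C@]3(O)[C@@H]12 | intermediate
14 | (3aS,5aR,7S,8S,9aS,9bS)-5a,8,9a-trihydroxy-5,8-dimethyl-1-methylidene-7-[(triethylsilyl)oxy]-3a,5a,6,7,8,9,9a,9b-octahydronaphtho[2,1-b]furan-2(1H)-one | C=C1C(=O)O[C@H]2C=C(C)[C@]3(O)C[C@H](O[Si](CC)(CC)CC)[C@@](C)(O)C[C@]3(O)[C@@H]12 | intermediate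
15 | (3aS,6S,7S,10Z,11aS)-6-hydroxy-6,10-dimethyl-3-methylidene-7-[(triethylsilyl)oxy]-3a,5,6,7,8,11a-hexahydrocyclodeca[b]furan-2,4,9(3H)-trione | C=C1C(=O)O[C@H]2/C=C(/C)C(=O)C[C@H](O[Si](CC)(CC)CC)[C@@](C)(O)CC(=O)[C@@H]12 | intermediate (not isolated)
16 | (3aR,4R,6S,7S,10Z,11aS)-4,6-dihydroxy-6,10-dimethyl-3-methylidene-7-[(triethylsilyl)oxy]-3a,4,5,6,7,8-hexahydrocyclodeca[b]furan-2,9(3H,11aH)-dione | C=C1C(=O)O[C@H]2/C=C(/C)C(=O)C[C@H](O[Si](CC)(CC)CC)[C@@](C)(O)C[C@@H](O)[C@@H]12 | intermediate
17 | (2Z)-2-methylbut-2-enoic acid (angelic acid) | C/C=C(/C)C(=O)O | starting material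
18 | (2Z)-2-methylbut-2-enoic 2,4,6-trichlorobenzoic anhydride | C/C=C(/C)C(=O)OC(=O)c1c(Cl)cc(Cl)cc1Cl | intermediate (not isolated)
19 | (3aR,4R,6S,7S,10Z,11aS)-6-hydroxy-6,10-dimethyl-3-methylidene-2,9-dioxo-7-[(triethylsilyl)oxy]-2,3,3a,4,5,6,7,8,9,11a-decahydrocyclodeca[b]furan-4-yl (2Z)-2-methylbut-2-enoate | C=C1C(=O)O[C@H]2/C=C(/C)C(=O)C[C@H](O[Si](CC)(CC)CC)[C@@](C)(O)C[C@@H](OC(=O)/C(C)=C\C)[C@@H]12 | intermediate
20 | (3aR,4R,6S,7S,10Z,11aS)-6,7-dihydroxy-6,10-dimethyl-3-methylidene-2,9-dioxo-2,3,3a,4,5,6,7,8,9,11a-decahydrocyclodeca[b]furan-4-yl (2Z)-2-methylbut-2-enoate | C=C1C(=O)O[C@H]2/C=C(/C)C(=O)C[C@H](O)[C@@](C)(O)C[C@@H](OC(=O)/C(C)=C\C)[C@@H]12 | target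

Total steps: 13. Longest linear sequence: 13 steps (1 to 20).

Steps most likely to fail

Step 3. Migratory insertion into a diene whose two ends are flanked by quaternary carbons may be slower than base-induced loss of the bromoacrylate (dehydrobromination, polymerisation) or β-hydride elimination from the allyl–palladium intermediate; transesterification of the new lactone onto the cis C8 hydroxyl could follow. The fallback sets out from 4 and annulates the diene with 2-bromoprop-2-en-1-ol (Pd(OAc)2, PPh3, KOAc, n-Bu4NCl, DMF, 80 °C), a partner that cannot polymerise and closes through an alkoxide, to give the cyclic ether (3aS,4S,7aS)-5,5-dimethoxy-6-methyl-3-methylidene-4-(2-methylprop-2-en-1-yl)-2,3,3a,4,5,7a-hexahydro-1-benzofuran-4-ol F1. Allylic oxidation of its O–CH2 group (CrO3 (5 mol %), t-BuOOH, CH2Cl2, rt) then gives lactone 6, where the route is rejoined.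

Step 2. [4+2] dimerisation or ketal exchange of dienone 2 may compete with the catalytic addition, and facial discrimination may be incomplete, leaving 4 of low enantiomeric purity. The fallback sets out from 2 and adds 2-methylallylmagnesium chloride (THF, −78 °C) to give racemic 6,6-dimethoxy-5-methyl-1-(2-methylprop-2-en-1-yl)cyclohexa-2,4-dien-1-ol F2. This is resolved by preparative chromatography on a chiral stationary phase (amylose tris(3,5-dimethylphenylcarbamate)); the (S)-enantiomer is 4, where the route is rejoined.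

Step 11. Hydride delivery within the ten-membered ring may not follow the six-membered chelate model and may give the C8 epimer, and a slow reduction exposes diketone 15 to enolisation toward C7 (epimerisation, β-elimination of the lactone carboxylate). The fallback sets out from 15, made as in step 11, and reduces it at once under acidic hydroxyl-directed conditions (Me4NBH(OAc)3, MeCN–AcOH, −30 °C). These deliver hydride from the C10–OH side and should give the 1,3-anti alcohol (3aR,4S,6S,7S,10Z,11aS)-4,6-dihydroxy-6,10-dimethyl-3-methylidene-7-[(triethylsilyl)oxy]-3a,4,5,6,7,8-hexahydrocyclodeca[b]furan-2,9(3H,11aH)-dione F3. Mitsunobu esterification with angelic acid 17 (PPh3, DIAD, toluene, 0 °C) inverts C8 and gives ester 19, where the route is rejoined.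

Further compounds
F1 | step 3 | (3aS,4S,7aS)-5,5-dimethoxy-6-methyl-3-methylidene-4-(2-methylprop-2-en-1-yl)-2,3,3a,4,5,7a-hexahydro-1-benzofuran-4-ol | C=C1CO[C@H]2C=C(C)C(OC)(OC)[C@](O)(CC(C)=C)[C@@H]12
F2 | step 2 | racemic 6,6-dimethoxy-5-methyl-1-(2-methylprop-2-en-1-yl)cyclohexa-2,4-dien-1-ol | COC1(OC)C(C)=CC=CC1(O)CC(C)=C
F3 | step 11 | (3aR,4S,6S,7S,10Z,11aS)-4,6-dihydroxy-6,10-dimethyl-3-methylidene-7-[(triethylsilyl)oxy]-3a,4,5,6,7,8-hexahydrocyclodeca[b]furan-2,9(3H,11aH)-dione | C=C1C(=O)O[C@H]2/C=C(/C)C(=O)C[C@H](O[Si](CC)(CC)CC)[C@@](C)(O)C[C@H](O)[C@@H]12
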